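| setting | winter | summer | flask |
|---|---|---|---|
| E | 0.42 M | 1.7 M | 0.84 M |
| Q | 1.2 equiv | 1.2 equiv | 1.20 equiv |
| remark | run made earlier | run made earlier |  |
| time |  |  | 80 min |

| run | time / min | E / % | Z / % |
|---|---|---|---|
| winter | 5.00 | 57.1 | 39.7 |
| winter | 8.00 | 49.3 | 45.3 |
| winter | 12.0 | 44.5 | 49.9 |
| winter | 20.0 | 37.5 | 52.7 |
| winter | 30.0 | 31.8 | 54.5 |
| winter | 40.0 | 26.4 | 54.8 |
| winter | 60.0 | 19.8 | 57.5 |
| summer | 10.0 | 32.6 | 50.8 |
| summer | 20.0 | 23.9 | 48.0 |
| summer | 30.0 | 17.7 | 46.5 |
| summer | 40.0 | 14.3 | 45.7 |
| summer | 50.0 | 10.0 | 46.1 |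
| summer | 60.0 | 7.2 | 45.1 |

(readings scatter by 0.5 percentage points)

- the earlier runs do not show how much of Q is bound; that part of a forecast is a guess

- part of the E that has reacted at 80 min
- share of the unused Q that is free and not bound as G, at 80 min

- The summer run starts 4.05 times as concentrated as the winter run, but the apparent first-order constant of its E tail, read from 20.0 min to 60.0 min, is 0.0300 /min against 0.0160 /min in the winter run.
- If you run each last reading forward with its own constant to 80 min, the E left is 0.0604 M in the winter run and 0.0672 M in the summer run, a factor of just 1.11.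
- Joining both ends by their geometric mean gives 0.0637 M: this is R, the residual molarity, the E expected in molar at that time with Q at these equivalents.
- For the flask at 0.84 M, R means 7.59% of the charge left, so my c is 92.4%.
- In the summer run Z sinks from 50.8% to 45.1% between 10.0 min and 60.0 min, but in the winter run it rises from 52.7% to 57.5% between 20.0 min and 60.0 min; so I would charge the flask as written and stop at 80 min, wary of a longer wait.
- The readings do not show how much Q sits in G, so fr stays a guess for me.
- The forecast, reading “a fast burst, then a slow tail”, gave c = 91%, just below my figure, and fr = 50%.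
- The flask gives c = 92.2% and fr = 13.6%.

    E + Q → D + Z (k = 0.00640 /M/s)
    Q + D ⇌ G, settled at all times (K = 660 /M)
    E + Z → J (k = 3.50 × 10⁻⁴ /M/s)
    D → L (k = 0.00540 /s)
    Q + Z → X (k = 6.30 × 10⁻⁴ /M/s)

- By 8.00 min, E + Q had 74% of its turnover up to the asked time behind it, and the flask held E 40.9%, Z 50.8% and G 0.451 M. From then to 80 min, with free Q at 3.32% of its charge at 40.0 min and 4.13% at the end, and G down to 0.264 M, E sank to 7.77%, or 0.0653 M against R = 0.0637 M, while J, both its E counted, rose from 5.83% to 32.5%.
- For the neighbour at 0.50 M, R gives 12.7% of E left and c = 87.3%; the computed neighbour has 12% left and c = 87.9%.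

The data stem from a simulated flask for substances that don't exist; scatter was added.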